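Locants used throughout (they follow the target, not lowest-locant rules): C1 (carbon bearing =CH2), C2 (CHOH), C3, C4 (CHBr), C5 (CMe2), C6 (spiro), C7, C8, C9 (CMeCl), C10 (CHBr), C11. Ring A is C1–C6, ring B is C6–C11. The target, compound 21, is (2R,4R,6S,9S,10S)-4,10-dibromo-9-chloro-5,5,9-trimethyl-1-methylidenespiro[5.5]undecan-2-ol.

## The problem

Target 21 is a spiro[5.5]undecane whose spiro atom C6 is bonded to a second quaternary carbon, C5, so the C5–C6 bond joins two fully substituted carbons and is the hardest bond to make. C6 is the only link between the stereocentres of ring A (C2, C4) and ring B (C9, C10), and it is stereogenic only because its two ring B arms differ three bonds away (C8H2 against C10HBr), so no local bias can set it. C4 is a secondary bromide next to CMe2; it is out of reach of SN2 chemistry and is best made by opening a bromiranium ion. C9/C10 is the anti adduct of BrCl to a C9=C10 alkene, but with both halogens equatorial and Br cis to C5, so Br+ must come from one face and chloride must open at C9 against the diaxial preference. C2–OH is allylic, axial, cis to C7 and trans to C4–Br. The fragile groups are the tertiary chloride with its vicinal bromide (E2, reductive elimination by zinc, cuprates or alkyllithiums) and the allylic alcohol beside the exocyclic alkene (ionisation, and Wagner–Meerwein shifts of any cation at C1 next to quaternary C6). The feature that opens the plan is that ring B carries its only carbon branch at C9, para to C6, so ring B is the reduced form of a para-substituted phenol (C9 = C–O, C6 = ipso carbon), while C4(Br)–C5(Me2) is the imprint of a prenyl bromiranium ion; an ipso attack of C6 on C5 makes the C5–C6 bond, ring A, the spiro atom and C4–Br at once. In the resulting cyclohexadienone 10 the two arms of ring B are identical, so C6 is not yet a stereocentre and can be set afterwards by a desymmetrisation.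

## Retrosynthesis

**C2–O (21 ⇒ 20).** The allylic C–O bond is cut first. In 20, C6 is quaternary and ring B is saturated, so C2 is the only allylic CH2 in the molecule and an allylic hydroxylation has no regiochemical choice. The neighbouring cut, α-hydroxylation of ketone 19 before methylenation, would need a protecting group and would make the neopentyl ketone harder to olefinate. The forward step must deliver oxygen to the face of C2 cis to C7.

**C1=CH2 (20 ⇒ 19 ⇒ 18 ⇒ 17).** The exocyclic carbon is cut back to ketone 19, which comes from alcohol 18 and its pivalate 17. The C1 oxygen is needed as a handle anyway; kept as a carbinol ester, it is the single stereocentre that steers step 5 and shields one face of ring B in step 9, and it is erased here. The forward methylenation must work on a neopentyl ketone without base, because the vicinal dihalide is present.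

**C9–Cl and C10–Br (17 ⇒ 15).** Both C–halogen bonds are cut to the C9=C10 alkene of 15 (anti addition of BrCl). Building the pair from a C9 ketone (α-bromination, methyl addition, OH to Cl) was rejected: the C9 cation would take chloride axially, cis to bromine. The addition is placed at the pivalate stage because 15 has only one alkene and the pivaloyloxy group covers the face cis to C1. The forward step needs Br+ on the face cis to C5 and chloride at C9.

**C9–CH3 and the oxidation pattern of ring B (15 ⇒ 14 ⇒ 12 ⇒ 10).** The methyl group is cut to enol triflate 14, which comes from enone 12 by conjugate reduction and enolate trapping, and 12 comes from dienone 10 by reduction of one of two equivalent-looking C=C bonds. The C9 oxygen of the phenol is thus used twice, as activator of the arene and as the site of the methyl group. The forward step from 10 must choose C7=C8 over C10=C11; this choice creates the C6 stereocentre.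

**C5–C6, the key cut (10 ⇒ 7).** Cutting the bond between the two quaternary carbons leads to the acyclic pivalate 7, a para-substituted aryl silyl ether with a prenyl terminus and one stereocentre. Cuts at C6–C7/C6–C11 (spiroannulation onto a finished ring A) leave C5–C6 and the neopentyl bromide to be made separately; a cut at C1–C6 gives no access to C4–Br. The forward reaction must attack at the ipso carbon, not the alkene-derived cation's other exits, and must relay C1 to C4.

**C1–C2 (7 ⇒ 6 ⇒ 5 ⇒ 4 ⇒ 1 + 2).** The chain is cut at C1–C2 to the Grignard reagent 3 from bromide 1 and to aldehyde 2. The carbinol configuration of 6 comes from an asymmetric transfer hydrogenation of ketone 5.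

## Roads not taken

Alternative 1: biomimetic bromonium cyclisation onto a tetrasubstituted alkene. Cut C5–C6 with the exocyclic alkene of (E)-γ-bisabolene A1 as nucleophile, to give 10-bromo-α-chamigrene A2. A1 must be a single geometric isomer of a tetrasubstituted alkene whose two ring substituents differ only at a remote ring alkene, and E/Z errors become C6 epimers. The bromiranium ion has no handle for absolute control. A2 carries two trisubstituted alkenes that must then be told apart. The symmetrical arene of 7 has no E/Z problem, and the C1 carbinol gives absolute control.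

Alternative 2: enolate allylation and ring-closing metathesis. Cut C9=C10 (metathesis) and C6–C11 (asymmetric allylic alkylation): the α-quaternary vinylogous ester A3 would close to spirocycle A4. This sets C6 and the ring B alkene well, but A4 has its oxygen at C3 instead of C2 and an unactivated neopentyl CH2 at C4. The C4 bromide would have to be forced in by substitution next to a quaternary carbon, and the oxygen moved by several redox steps.

Key step: step 5

Assumption (step 6): the (R)-antipode of the bisphosphine is written; which antipode delivers hydride to C7 of 10 cannot be derived from first principles and is fixed by the first experiment (both are commercial).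

## Route

Step 1
Reactants: 1 5-bromo-2-methylpent-2-ene; 2 4-[(tert-butyldimethylsilyl)oxy]benzaldehyde
Product: 4 rac-1-{4-[(tert-butyldimethylsilyl)oxy]phenyl}-5-methylhex-4-en-1-ol, via (4-methylpent-3-en-1-yl)magnesium bromide 3 (not isolated)
Conditions: Mg, THF, rt; then 2, 0 °C; H2O (NH4Cl buffer)
Reagents that add atoms: none
Why: Grignard formation from the homoallylic bromide and 1,2-addition to the aldehyde; the aryl silyl ether is inert, and the carbinol is left racemic because it is oxidised in step 2.

Step 2
Reactants: 4 rac-1-{4-[(tert-butyldimethylsilyl)oxy]phenyl}-5-methylhex-4-en-1-ol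
Product: 5 1-{4-[(tert-butyldimethylsilyl)oxy]phenyl}-5-methylhex-4-en-1-one
Conditions: Dess–Martin periodinane, NaHCO3, CH2Cl2, rt
Reagents that add atoms: none
Why: Dess–Martin oxidation of a benzylic alcohol; the trisubstituted alkene and the silyl ether are untouched.

Step 3
Reactants: 5 1-{4-[(tert-butyldimethylsilyl)oxy]phenyl}-5-methylhex-4-en-1-one
Product: 6 (1R)-1-{4-[(tert-butyldimethylsilyl)oxy]phenyl}-5-methylhex-4-en-1-ol
Conditions: RuCl(p-cymene)[(R,R)-TsDPEN] (1 mol%), HCO2H/Et3N 5:2, rt
Reagents that add atoms: none
Why: Noyori asymmetric transfer hydrogenation of an aryl alkyl ketone; the (R,R)-catalyst should give the (R)-carbinol as it does with acetophenone, and the Ru hydride does not reduce the isolated alkene. This centre relays to C4 in step 5 and is erased in step 11.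

Step 4
Reactants: 6 (1R)-1-{4-[(tert-butyldimethylsilyl)oxy]phenyl}-5-methylhex-4-en-1-ol
Product: 7 (1R)-1-{4-[(tert-butyldimethylsilyl)oxy]phenyl}-5-methylhex-4-en-1-yl 2,2-dimethylpropanoate
Conditions: PivCl, pyridine, DMAP (cat.), CH2Cl2, 0 °C to rt
Reagents that add atoms: pivaloyl chloride, CC(C)(C)C(Cl)=O
Why: Acylation of a secondary alcohol; an ester oxygen does not capture the bromiranium ion of step 5 (a free or silylated hydroxyl would close a tetrahydropyran), the pivalate survives L-Selectride in step 7, and it keeps the C1 oxygen from fragmenting dienone 10 by a retro-aldol path.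

Step 5
Reactants: 7 (1R)-1-{4-[(tert-butyldimethylsilyl)oxy]phenyl}-5-methylhex-4-en-1-yl 2,2-dimethylpropanoate
Product: 10 (1R,4R)-4-bromo-5,5-dimethyl-9-oxospiro[5.5]undeca-7,10-dien-1-yl 2,2-dimethylpropanoate, via bromiranium ion 8 (not isolated), via O-silyl spirocyclohexadienyl cation 9 (not isolated)
Conditions: BDSB (1.1 equiv), MeNO2, −25 °C, 10 min; then aq. NaHCO3/Na2SO3
Reagents that add atoms: bromodiethylsulfonium bromopentachloroantimonate (BDSB, written as Et2SBr+ Br− · SbCl5), CC[S+](Br)CC.[Br-].Cl[Sb](Cl)(Cl)(Cl)Cl
Why: Proposed new method: BDSB transfers Br+ to the trisubstituted C4=C5 alkene, which is far more nucleophilic than the silyl aryl ether, and bromiranium ion 8 is opened at its tertiary carbon C5 by the ipso carbon C6, which is para to the silyloxy group and so the most nucleophilic ring position, whereas the carbons ortho to the chain are meta to oxygen and would close a seven-membered ring. The closest known reaction types are bromonium-initiated cation–π cyclisations of prenyl termini onto arenes (Friedel–Crafts termination) and electrophilic ipso-cyclisations that give spirocyclohexadienones (Ar1-6 participation, halonium-induced ipso-spirocyclisation of para-alkoxyaryl alkynes); their combination is new. Ring A closes by a 6-endo opening of the bromiranium ion that is at the same time a spiro (ipso) closure on the arene, and cation 9 is discharged irreversibly when Et2S or halide removes the silyl group, which should outrun a 1,2-shift to a ring-expanded phenol. Backside opening puts C4–Br anti to the new C5–C6 bond, i.e. equatorial in the chair transition state, and the C1 pivaloyloxy group must also be equatorial because an axial C1–O bond would be syn-diaxial to a C5 methyl group and nearly eclipsed with an ortho C–H, so the 1,4-trans ring with (4R) follows from (1R). The two diastereomeric bromiranium ions are expected to interconvert by Br+ transfer to Et2S and to free alkene, so the mixture should be funnelled through the favoured chair (Curtin–Hammett); any (1R,4S) isomer is removed by chromatography here, since it would become the enantiomeric series after step 11. C6 is not yet a stereocentre because ring B of 10 is a symmetrical dienone. The step needs alkene-over-arene chemoselectivity and ipso-over-elimination capture, secured by the para silyloxy group and the six-membered chair.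

Step 6
Reactants: 10 (1R,4R)-4-bromo-5,5-dimethyl-9-oxospiro[5.5]undeca-7,10-dien-1-yl 2,2-dimethylpropanoate
Product: 12 (1R,4R,6R)-4-bromo-5,5-dimethyl-9-oxospiro[5.5]undec-10-en-1-yl 2,2-dimethylpropanoate, via silyl dienol ether 11 (not isolated)
Conditions: Cu(OAc)2 (5 mol%), (R)-DTBM-SEGPHOS (5.5 mol%), (EtO)2MeSiH, toluene, 0 °C; then 1 M HCl, THF
Reagents that add atoms: none
Why: CuH-catalysed asymmetric conjugate reduction, a known desymmetrisation of 4,4-disubstituted cyclohexa-2,5-dienones: the chiral Cu–H should add hydride to C7, the β-carbon on the side of ring A that carries the C1 oxygen, and leave C10=C11, which makes C6 a stereocentre (6R). The product is stored as silyl dienol ether 11, which is no longer an enone, so a second reduction cannot occur before acidic work-up releases 12.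

Step 7
Reactants: 12 (1R,4R,6R)-4-bromo-5,5-dimethyl-9-oxospiro[5.5]undec-10-en-1-yl 2,2-dimethylpropanoate
Product: 14 (1R,4R,6R)-4-bromo-5,5-dimethyl-9-{[(trifluoromethyl)sulfonyl]oxy}spiro[5.5]undec-9-en-1-yl 2,2-dimethylpropanoate, via lithium enolate 13 (not isolated)
Conditions: L-Selectride, THF, −78 °C; then PhNTf2, −78 to 0 °C
Reagents that add atoms: N-phenylbis(trifluoromethanesulfonimide), O=S(=O)(N(c1ccccc1)S(=O)(=O)C(F)(F)F)C(F)(F)F
Why: Conjugate reduction of a β-unsubstituted (4,4-disubstituted) cyclohexenone with L-Selectride gives enolate 13 regiospecifically between C9 and C10, and O-triflation fixes the future position of the ring B alkene; the pivalate and the neopentyl bromide should not react at −78 °C.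

Step 8
Reactants: 14 (1R,4R,6R)-4-bromo-5,5-dimethyl-9-{[(trifluoromethyl)sulfonyl]oxy}spiro[5.5]undec-9-en-1-yl 2,2-dimethylpropanoate
Product: 15 (1R,4R,6R)-4-bromo-5,5,9-trimethylspiro[5.5]undec-9-en-1-yl 2,2-dimethylpropanoate
Conditions: MeZnCl, Pd(PPh3)4 (5 mol%), THF, 50 °C
Reagents that add atoms: methylzinc chloride, C[Zn]Cl
Why: Negishi cross-coupling of an alkenyl triflate with a methylzinc reagent; Pd(0)/PPh3 does not insert into the unactivated secondary C4–Br bond, and no stereocentre is touched.

Step 9
Reactants: 15 (1R,4R,6R)-4-bromo-5,5,9-trimethylspiro[5.5]undec-9-en-1-yl 2,2-dimethylpropanoate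
Product: 17 (1R,4R,6R,9S,10S)-4,10-dibromo-9-chloro-5,5,9-trimethylspiro[5.5]undecan-1-yl 2,2-dimethylpropanoate, via ring B bromiranium ion 16 (not isolated)
Conditions: Bu4N+ BrCl2−, CH2Cl2, −78 to −40 °C
Reagents that add atoms: tetrabutylammonium dichlorobromide (written as Bu4N+ Cl− · BrCl), CCCC[N+](CCCC)(CCCC)CCCC.[Cl-].ClBr
Why: Anti addition of BrCl through bromiranium ion 16: Br+ is expected on the face of C9=C10 cis to C5, because in the half-chair of ring B the quaternary C5 is pseudo-equatorial, C1 is pseudo-axial and its pivaloyloxy group (anti to C6–C5) lies over the other face, the situation of a 5α-Δ2-steroid with its angular methyl group. Chloride should then open 16 at the tertiary C9 (Markovnikov) from the side of C1, giving the trans-diequatorial (9S,10S) bromochloride with the C9 methyl axial; the competing diaxial opening at C10 would have to pass under the pivalate.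

Step 10
Reactants: 17 (1R,4R,6R,9S,10S)-4,10-dibromo-9-chloro-5,5,9-trimethylspiro[5.5]undecan-1-yl 2,2-dimethylpropanoate
Product: 18 (1R,4R,6R,9S,10S)-4,10-dibromo-9-chloro-5,5,9-trimethylspiro[5.5]undecan-1-ol
Conditions: DIBAL-H (2.5 equiv), CH2Cl2, −78 to −20 °C; Rochelle salt
Reagents that add atoms: none
Why: Reductive cleavage of the hindered pivalate with DIBAL-H at low temperature; alkyl bromides and the tertiary chloride are not reduced and no base is present that could eliminate HX.

Step 11
Reactants: 18 (1R,4R,6R,9S,10S)-4,10-dibromo-9-chloro-5,5,9-trimethylspiro[5.5]undecan-1-ol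
Product: 19 (4R,6R,9S,10S)-4,10-dibromo-9-chloro-5,5,9-trimethylspiro[5.5]undecan-1-one
Conditions: Dess–Martin periodinane, NaHCO3, CH2Cl2, rt
Reagents that add atoms: none
Why: Dess–Martin oxidation of the neopentyl secondary alcohol under buffered, non-basic conditions; the C1 relay stereocentre is erased.

Step 12
Reactants: 19 (4R,6R,9S,10S)-4,10-dibromo-9-chloro-5,5,9-trimethylspiro[5.5]undecan-1-one
Product: 20 (4R,6S,9S,10S)-4,10-dibromo-9-chloro-5,5,9-trimethyl-1-methylidenespiro[5.5]undecane
Conditions: Tebbe reagent, pyridine (cat.), THF/toluene, −40 °C to rt; aq. NaOH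
Reagents that add atoms: Tebbe reagent (written as Cp2Ti=CH2 · ClAlMe2), C[Al](C)Cl.C=[Ti](C1C=CC=C1)C1C=CC=C1
Why: Tebbe methylenation, suited to hindered and enolisable ketones; the reagent is not basic enough to eliminate the vicinal dihalide, unlike a phosphorus ylide at the temperature this neopentyl ketone would need. The C6 descriptor changes from R to S by CIP priority only.

Step 13
Reactants: 20 (4R,6S,9S,10S)-4,10-dibromo-9-chloro-5,5,9-trimethyl-1-methylidenespiro[5.5]undecane
Product: 21 (2R,4R,6S,9S,10S)-4,10-dibromo-9-chloro-5,5,9-trimethyl-1-methylidenespiro[5.5]undecan-2-ol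
Conditions: SeO2 (0.5 equiv), t-BuOOH (3 equiv), CH2Cl2, rt
Reagents that add atoms: tert-butyl hydroperoxide, CC(C)(C)OO (terminal oxygen source; the oxygen is passed on by catalytic selenium dioxide, O=[Se]=O)
Why: SeO2 allylic hydroxylation (ene reaction, then [2,3]-sigmatropic shift); C2 is the only allylic CH2 because C6 is quaternary and ring B no longer has an alkene. In the [2,3] shift oxygen is expected on the pseudo-axial lobe of C2, the usual course with methylenecyclohexanes, which is the face cis to C7 and gives (2R); this face is flanked by the axial C7 methylene, so the step is listed among the uncertain ones.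

## Compound list

1 | 5-bromo-2-methylpent-2-ene | CC(C)=CCCBr | starting material
2 | 4-[(tert-butyldimethylsilyl)oxy]benzaldehyde | O=Cc1ccc(O[Si](C)(C)C(C)(C)C)cc1 | starting material
3 | (4-methylpent-3-en-1-yl)magnesium bromide | CC(C)=CCC[Mg]Br | intermediate
4 | rac-1-{4-[(tert-butyldimethylsilyl)oxy]phenyl}-5-methylhex-4-en-1-ol | OC(CCC=C(C)C)c1ccc(O[Si](C)(C)C(C)(C)C)cc1 | intermediate
5 | 1-{4-[(tert-butyldimethylsilyl)oxy]phenyl}-5-methylhex-4-en-1-one | O=C(CCC=C(C)C)c1ccc(O[Si](C)(C)C(C)(C)C)cc1 | intermediate
6 | (1R)-1-{4-[(tert-butyldimethylsilyl)oxy]phenyl}-5-methylhex-4-en-1-ol | O[C@H](CCC=C(C)C)c1ccc(O[Si](C)(C)C(C)(C)C)cc1 | intermediate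
7 | (1R)-1-{4-[(tert-butyldimethylsilyl)oxy]phenyl}-5-methylhex-4-en-1-yl 2,2-dimethylpropanoate | CC(C)(C)C(=O)O[C@H](CCC=C(C)C)c1ccc(O[Si](C)(C)C(C)(C)C)cc1 | intermediate
8 | (1R)-1-{4-[(tert-butyldimethylsilyl)oxy]phenyl}-3-[(2R)-3,3-dimethylbromiran-1-ium-2-yl]propyl 2,2-dimethylpropanoate | CC(C)(C)C(=O)O[C@H](CC[C@H]1[Br+]C1(C)C)c1ccc(O[Si](C)(C)C(C)(C)C)cc1 | intermediate
9 | (1R,4R)-4-bromo-9-[(tert-butyldimethylsilyl)oxy]-5,5-dimethylspiro[5.5]undeca-7,10-dien-9-ylium-1-yl 2,2-dimethylpropanoate (drawn as the O-silyl oxocarbenium form) | CC(C)(C)C(=O)O[C@@H]1CC[C@@H](Br)C(C)(C)C12C=CC(=[O+][Si](C)(C)C(C)(C)C)C=C2 | intermediate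
10 | (1R,4R)-4-bromo-5,5-dimethyl-9-oxospiro[5.5]undeca-7,10-dien-1-yl 2,2-dimethylpropanoate | CC(C)(C)C(=O)O[C@@H]1CC[C@@H](Br)C(C)(C)C12C=CC(=O)C=C2 | intermediate
11 | (1R,4R,6R)-4-bromo-9-{[diethoxy(methyl)silyl]oxy}-5,5-dimethylspiro[5.5]undeca-8,10-dien-1-yl 2,2-dimethylpropanoate | CC(C)(C)C(=O)O[C@@H]1CC[C@@H](Br)C(C)(C)[C@]12CC=C(O[Si](C)(OCC)OCC)C=C2 | intermediate
12 | (1R,4R,6R)-4-bromo-5,5-dimethyl-9-oxospiro[5.5]undec-10-en-1-yl 2,2-dimethylpropanoate | CC(C)(C)C(=O)O[C@@H]1CC[C@@H](Br)C(C)(C)[C@]12CCC(=O)C=C2 | intermediate
13 | lithium (1R,4R,6R)-4-bromo-1-[(2,2-dimethylpropanoyl)oxy]-5,5-dimethylspiro[5.5]undec-9-en-9-olate | CC(C)(C)C(=O)O[C@@H]1CC[C@@H](Br)C(C)(C)[C@]12CCC(O[Li])=CC2 | intermediate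
14 | (1R,4R,6R)-4-bromo-5,5-dimethyl-9-{[(trifluoromethyl)sulfonyl]oxy}spiro[5.5]undec-9-en-1-yl 2,2-dimethylpropanoate | CC(C)(C)C(=O)O[C@@H]1CC[C@@H](Br)C(C)(C)[C@]12CCC(OS(=O)(=O)C(F)(F)F)=CC2 | intermediate
15 | (1R,4R,6R)-4-bromo-5,5,9-trimethylspiro[5.5]undec-9-en-1-yl 2,2-dimethylpropanoate | CC(C)(C)C(=O)O[C@@H]1CC[C@@H](Br)C(C)(C)[C@]12CCC(C)=CC2 | intermediate
16 | ring B bromiranium ion of 15 (Br+ bridging C9 and C10 on the face cis to C5) | CC(C)(C)C(=O)O[C@@H]1CC[C@@H](Br)C(C)(C)[C@]12CC[C@@]3(C)[Br+][C@H]3C2 | intermediate
17 | (1R,4R,6R,9S,10S)-4,10-dibromo-9-chloro-5,5,9-trimethylspiro[5.5]undecan-1-yl 2,2-dimethylpropanoate | CC(C)(C)C(=O)O[C@@H]1CC[C@@H](Br)C(C)(C)[C@]12CC[C@](C)(Cl)[C@@H](Br)C2 | intermediate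
18 | (1R,4R,6R,9S,10S)-4,10-dibromo-9-chloro-5,5,9-trimethylspiro[5.5]undecan-1-ol | O[C@@H]1CC[C@@H](Br)C(C)(C)[C@]12CC[C@](C)(Cl)[C@@H](Br)C2 | intermediate
19 | (4R,6R,9S,10S)-4,10-dibromo-9-chloro-5,5,9-trimethylspiro[5.5]undecan-1-one | O=C1CC[C@@H](Br)C(C)(C)[C@]12CC[C@](C)(Cl)[C@@H](Br)C2 | intermediate
20 | (4R,6S,9S,10S)-4,10-dibromo-9-chloro-5,5,9-trimethyl-1-methylidenespiro[5.5]undecane | C=C1CC[C@@H](Br)C(C)(C)[C@]12CC[C@](C)(Cl)[C@@H](Br)C2 | intermediate
21 | (2R,4R,6S,9S,10S)-4,10-dibromo-9-chloro-5,5,9-trimethyl-1-methylidenespiro[5.5]undecan-2-ol | C=C1[C@H](O)C[C@@H](Br)C(C)(C)[C@]12CC[C@](C)(Cl)[C@@H](Br)C2 | target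

## Step count and least certain steps

Total step count: 13. Longest linear sequence: 13 steps (1 and 2 to 21).

**Step 5 (key step, Proposed new method).** The bromiranium ion may not be captured at the ipso carbon: it can lose a proton to an allylic bromide, the arene can be brominated, cation 9 can undergo a 1,2-shift to a ring-expanded phenol before desilylation, or the benzylic pivalate can ionise and lose the relay stereocentre.

**Step 6.** Hydride delivery may be slow or unselective, because both β-carbons of the dienone are flanked by the C1 oxygen on one side and a C5 methyl on the other, and the resident centres may oppose the ligand. The fallback sets out from 10: both C=C bonds are hydrogenated (H2, Rh/Al2O3) to (1R,4R)-4-bromo-5,5-dimethyl-9-oxospiro[5.5]undecan-1-yl 2,2-dimethylpropanoate F2. Deprotonation with a chiral lithium amide (lithium (R,R)-bis(1-phenylethyl)amide, LiCl, THF, −100 °C) then selects between the two α-methylene groups and gives enolate 13 directly; trapping with PhNTf2 rejoins the route at triflate 14. This also bypasses the conjugate reduction of step 7.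

**Step 9.** Facial control of Br+ delivery or the site of chloride opening may be poor (the diaxial pathway through the other bromiranium face gives the C9/C10 diastereomer; opening at C10 gives the regioisomer), and the C9 cation may lose a proton. The fallback moves the addition to a substrate with a different shield. It sets out from 15: DIBAL-H removes the pivalate to give (1R,4R,6R)-4-bromo-5,5,9-trimethylspiro[5.5]undec-9-en-1-ol F3, and Dess–Martin oxidation gives ketone F1. In F1 the C1 carbonyl oxygen eclipses C6–C11 and covers the C10 end of the same face without a bulky ester over C9. Bromochlorination of F1 rejoins the route at ketone 19.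

**Step 12.** Methylenation of the neopentyl ketone may be incomplete, or HX may be eliminated from ring B. The fallback sets out from 19: MeMgBr/CeCl3 adds to give the tertiary alcohol (4R,6R,9S,10S)-4,10-dibromo-9-chloro-1,5,5,9-tetramethylspiro[5.5]undecan-1-ol F4. Dehydration (SOCl2, pyridine) gives a mixture of 20, which goes on to step 13, and the endocyclic alkene (4R,6S,9S,10S)-4,10-dibromo-9-chloro-1,5,5,9-tetramethylspiro[5.5]undec-1-ene F5. F5 is converted by a Schenck ene reaction with singlet oxygen (hydrogen abstraction from the methyl group geminal to quaternary C6) into the allylic hydroperoxide F6, whose reduction with PPh3 rejoins the route at 21.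

**Step 13.** Oxygen may be delivered to the wrong face of C2, since the axial trajectory is flanked by C7. The fallback sets out from 20: oxidation is taken through to the ketone (SeO2/t-BuOOH, then Dess–Martin periodinane on the crude alcohol mixture) to give (4R,6S,9S,10S)-4,10-dibromo-9-chloro-5,5,9-trimethyl-1-methylidenespiro[5.5]undecan-2-one F7. DIBAL-H at −78 °C should attack the C2 carbonyl from the equatorial side, away from the axial C7 methylene, to give the axial (2R) alcohol 21.

## Further compounds

F1 | step 9 | (4R,6R)-4-bromo-5,5,9-trimethylspiro[5.5]undec-9-en-1-one | O=C1CC[C@@H](Br)C(C)(C)[C@]12CCC(C)=CC2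
F2 | step 6 | (1R,4R)-4-bromo-5,5-dimethyl-9-oxospiro[5.5]undecan-1-yl 2,2-dimethylpropanoate | CC(C)(C)C(=O)O[C@@H]1CC[C@@H](Br)C(C)(C)C12CCC(=O)CC2
F3 | step 9 | (1R,4R,6R)-4-bromo-5,5,9-trimethylspiro[5.5]undec-9-en-1-ol | O[C@@H]1CC[C@@H](Br)C(C)(C)[C@]12CCC(C)=CC2
F4 | step 12 | (4R,6R,9S,10S)-4,10-dibromo-9-chloro-1,5,5,9-tetramethylspiro[5.5]undecan-1-ol (C1 configuration open) | CC1(O)CC[C@@H](Br)C(C)(C)[C@]12CC[C@](C)(Cl)[C@@H](Br)C2
F5 | step 12 | (4R,6S,9S,10S)-4,10-dibromo-9-chloro-1,5,5,9-tetramethylspiro[5.5]undec-1-ene | CC1=CC[C@@H](Br)C(C)(C)[C@]12CC[C@](C)(Cl)[C@@H](Br)C2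
F6 | step 12 | (2R,4R,6S,9S,10S)-4,10-dibromo-9-chloro-2-hydroperoxy-5,5,9-trimethyl-1-methylidenespiro[5.5]undecane | C=C1[C@H](OO)C[C@@H](Br)C(C)(C)[C@]12CC[C@](C)(Cl)[C@@H](Br)C2
F7 | step 13 | (4R,6S,9S,10S)-4,10-dibromo-9-chloro-5,5,9-trimethyl-1-methylidenespiro[5.5]undecan-2-one | C=C1C(=O)C[C@@H](Br)C(C)(C)[C@]12CC[C@](C)(Cl)[C@@H](Br)C2
A1 | alternative 1 | (E)-γ-bisabolene, (E)-1-methyl-4-(6-methylhept-5-en-2-ylidene)cyclohex-1-ene | CC(C)=CCC/C(C)=C1/CC=C(C)CC1
A2 | alternative 1 | (4R,6S)-4-bromo-1,5,5,9-tetramethylspiro[5.5]undeca-1,9-diene (10-bromo-α-chamigrene) | CC1=CC[C@@H](Br)C(C)(C)[C@]12CCC(C)=CC2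
A3 | alternative 2 | (6R)-5,5-dimethyl-6-(3-methylbut-3-en-1-yl)-3-(2-methylpropoxy)-6-(prop-2-en-1-yl)cyclohex-2-en-1-one | O=C1C=C(OCC(C)C)CC(C)(C)[C@]1(CC=C)CCC(C)=C
A4 | alternative 2 | (6R)-5,5,9-trimethyl-3-(2-methylpropoxy)spiro[5.5]undeca-2,9-dien-1-one | O=C1C=C(OCC(C)C)CC(C)(C)[C@]12CCC(C)=CC2
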